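**Retrosynthetic overview**

- The strategy rests on the trans-3,4-disubstituted γ-butyrolactone. C3, next to the carbonyl, carries the ring A 4-hydroxy-3-methoxybenzyl arm. The adjacent C4 carries the CH2 arm that ends at C5 of the dihydrobenzofuran. These two neighbouring ring carbons are the enolate carbon and the acceptor carbon of a butenolide.
- The C4–CH2(benzofuranyl) and C3–CH2(ring A) bonds are cut together. This gives a menthol-derived 5-alkoxybutenolide, the benzofuranyl carbanion equivalent ArCH(SPh)2 and a benzylic bromide. Sulfur, menthol and the protecting groups are removed afterwards.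
- The dihydrobenzofuran is cut at O1–C2 (a phenol captures a benzylic cation) and at C2–C3 (oxazolidinone syn aldol of an arylacetyl imide with O-benzylvanillin). The arylacetic acid comes from 5-iodovanillin by a Negishi–Reformatsky coupling.
- Ring order: the lactone ring exists from step 1, and the dihydrofuran ring closes in step 13. The key step closes no ring. The lactone is opened and re-closed in step 18, where the acetal carbon becomes CH2.

Key step: step 16

Remark on the chemistry: lactone atoms are numbered O1, C2 (C=O), C3, C4, C5, and benzofuran atoms O1, C2, C3, C3a, C4–C7, C7a. The ring closure of step 13 is assumed to run under thermodynamic control, so the auxiliary only has to fix C3 of the benzofuran.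

**Step 1**
Reactants: 1 furfural
Product: 3 5-hydroxyfuran-2(5H)-one (racemic, labile lactol), via furan endoperoxide 2 (not isolated)
Conditions: O2, rose bengal (cat.), MeOH, visible light, 0–20 °C
Reagents that add atoms: dioxygen, O=O
Why: Singlet-oxygen [4+2] cycloaddition to the furan gives endoperoxide 2, which methanol cleaves at the formyl carbon to the hydroxybutenolide, and no configuration has to be controlled because C5 is a labile lactol centre.

**Step 2**
Reactants: 3 5-hydroxyfuran-2(5H)-one; 4 l-menthol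
Product: 5 (5R)-5-(l-menthyloxy)furan-2(5H)-one
Conditions: neat, 100 °C, water removed in a slow N2 stream; crystallisation from petroleum ether, −20 °C; mother liquor re-equilibrated with TsOH·H2O (cat.) and recrystallised
Reagents that add atoms: none
Why: Lactol-to-acetal exchange (acetalisation) gives both C5 epimers, which interconvert under acid, and selective crystallisation of the (5R) epimer with recycling of the mother liquor sets C5.

**Step 3**
Reactants: 6 vanillin
Product: 7 4-(benzyloxy)-3-methoxybenzaldehyde (O-benzylvanillin)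
Conditions: BnBr, K2CO3, DMF, rt
Reagents that add atoms: benzyl bromide, BrCc1ccccc1
Why: Williamson ether synthesis on the acidic phenol, which is the only nucleophilic site.

**Step 4**
Reactants: 7 O-benzylvanillin
Product: 8 [4-(benzyloxy)-3-methoxyphenyl]methanol
Conditions: NaBH4, MeOH, 0 °C
Reagents that add atoms: none
Why: Borohydride reduction of an aromatic aldehyde, with the aryl ethers inert.

**Step 5**
Reactants: 8 [4-(benzyloxy)-3-methoxyphenyl]methanol
Product: 9 4-(benzyloxy)-3-methoxybenzyl bromide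
Conditions: PBr3 (0.4 equiv), Et2O, 0 °C; used the same day
Reagents that add atoms: phosphorus tribromide, BrP(Br)Br
Why: Bromination of a benzylic alcohol through its phosphite ester (SN2 by bromide), kept cold and used fresh because the electron-rich bromide is labile.

**Step 6**
Reactants: 10 5-iodovanillin
Product: 11 3-iodo-5-methoxy-4-(methoxymethoxy)benzaldehyde
Conditions: MOMCl, iPr2NEt, CH2Cl2, 0 °C → rt
Reagents that add atoms: chloromethyl methyl ether, COCCl
Why: O-Alkylation of the phenol as its MOM ether, a group that tolerates zinc enolates, base, boron triflate and hydride and leaves under the acid used later for ring closure.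

**Step 7**
Reactants: 11 3-iodo-5-methoxy-4-(methoxymethoxy)benzaldehyde
Product: 12 2-[3-iodo-5-methoxy-4-(methoxymethoxy)phenyl]-1,3-dioxolane
Conditions: ethylene glycol, HC(OEt)3, TsOH·H2O (2 mol%), CH2Cl2, rt
Reagents that add atoms: ethylene glycol, OCCO
Why: Acetalisation with an orthoester as water scavenger runs at room temperature with a trace of acid, which the aryl MOM ether survives.

**Step 8**
Reactants: 12 2-[3-iodo-5-methoxy-4-(methoxymethoxy)phenyl]-1,3-dioxolane
Product: 13 ethyl 2-[5-(1,3-dioxolan-2-yl)-3-methoxy-2-(methoxymethoxy)phenyl]acetate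
Conditions: BrZnCH2CO2Et (1.5 equiv, THF solution), Pd2(dba)3 (2 mol%), XPhos (8 mol%), THF, 50 °C
Reagents that add atoms: (2-ethoxy-2-oxoethyl)zinc bromide, CCOC(=O)C[Zn]Br
Why: Negishi-type coupling of a Reformatsky reagent (palladium-catalysed ester α-arylation) proceeds by oxidative addition of the aryl iodide to zerovalent palladium, transmetalation and reductive elimination, and the neutral zinc enolate leaves the acetal and the MOM ether alone.

**Step 9**
Reactants: 13 ethyl arylacetate
Product: 14 2-[5-(1,3-dioxolan-2-yl)-3-methoxy-2-(methoxymethoxy)phenyl]acetic acid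
Conditions: LiOH·H2O, THF–H2O, rt; then 1 M KHSO4 to pH 4, 0 °C, immediate extraction
Reagents that add atoms: lithium hydroxide, [Li+].[OH-]
Why: Saponification of an unhindered ester, with a cold and only weakly acidic work-up so that both acetal-type groups survive.

**Step 10**
Reactants: 14 arylacetic acid; 15 (S)-4-benzyl-1,3-oxazolidin-2-one
Product: 17 (S)-4-benzyl-3-{2-[5-(1,3-dioxolan-2-yl)-3-methoxy-2-(methoxymethoxy)phenyl]acetyl}-1,3-oxazolidin-2-one, via mixed pivalic anhydride 16 (not isolated)
Conditions: PivCl, Et3N, THF, −20 °C; then LiCl, 15, −20 °C → rt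
Reagents that add atoms: none
Why: Mixed-anhydride N-acylation of the oxazolidinone, in which the auxiliary attacks the less hindered arylacetyl carbonyl of 16.

**Step 11**
Reactants: 17 arylacetyl imide; 7 O-benzylvanillin
Product: 20 (S)-4-benzyl-3-{(2S,3S)-3-[4-(benzyloxy)-3-methoxyphenyl]-2-[5-(1,3-dioxolan-2-yl)-3-methoxy-2-(methoxymethoxy)phenyl]-3-hydroxypropanoyl}-1,3-oxazolidin-2-one, via Z-boron enolate 18 (not isolated), via boron aldolate 19 (not isolated)
Conditions: Bu2BOTf (1.2 equiv), iPr2NEt (1.3 equiv), CH2Cl2, −78 → 0 °C; 7, −78 → 0 °C; pH 7 buffer, MeOH, 30% H2O2, 0 °C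
Reagents that add atoms: none
Why: Evans syn aldol, in which Z-enolate 18 reacts through a chair Zimmerman–Traxler transition state on the face away from the benzyl group of the (S)-auxiliary, setting the aryl-bearing carbon as (2S) (the later benzofuran C3) and the carbinol carbon as (3S).

**Step 12**
Reactants: 20 syn aldol
Product: 21 (1S,2R)-1-[4-(benzyloxy)-3-methoxyphenyl]-2-[5-(1,3-dioxolan-2-yl)-3-methoxy-2-(methoxymethoxy)phenyl]propane-1,3-diol
Conditions: LiBH4, MeOH (2 equiv), THF, 0 °C
Reagents that add atoms: none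
Why: Reductive cleavage of the N-acyloxazolidinone, in which hydride attacks the exocyclic imide carbonyl at 0 °C and gives the primary alcohol without disturbing the neighbouring stereocentre, the acetal or the MOM ether.

**Step 13**
Reactants: 21 diol
Product: 23 (2S,3R)-2-[4-(benzyloxy)-3-methoxyphenyl]-3-(hydroxymethyl)-7-methoxy-2,3-dihydro-1-benzofuran-5-carbaldehyde, via free phenol 22 (not isolated)
Conditions: 3 M aq HCl–THF (1:3), 45 °C
Reagents that add atoms: water, O
Why: Acid cascade in which hydrolysis of the dioxolane and the MOM ether frees phenol 22, the 4-benzyloxy-3-methoxybenzylic alcohol ionises, and the phenol captures the cation in a reversible 5-exo closure (SN1 etherification), so that C2 settles trans to the CH2OH group on the fixed C3 and the (2S,3R) isomer should result.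

**Step 14**
Reactants: 23 hydroxy aldehyde
Product: 24 {(2S,3R)-2-[4-(benzyloxy)-3-methoxyphenyl]-5-[bis(phenylthio)methyl]-7-methoxy-2,3-dihydro-1-benzofuran-3-yl}methanol
Conditions: PhSH (2.2 equiv), BF3·OEt2 (0.3 equiv), CH2Cl2, −30 → 0 °C
Reagents that add atoms: thiophenol, Sc1ccccc1
Why: Lewis-acid thioacetalisation, in which the alkoxy-stabilised thionium ion of the aldehyde forms far more easily at low temperature than the ring C2–O bond ionises, so only the aldehyde reacts and no silyl group is yet present to be lost.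

**Step 15**
Reactants: 24 dithioacetal alcohol
Product: 25 tert-butyldimethylsilyl ether of 24, i.e. (2S,3R)-2-[4-(benzyloxy)-3-methoxyphenyl]-5-[bis(phenylthio)methyl]-3-[(tert-butyldimethylsilyloxy)methyl]-7-methoxy-2,3-dihydro-1-benzofuran
Conditions: TBSCl, imidazole, DMF, rt
Reagents that add atoms: tert-butyldimethylsilyl chloride, CC(C)(C)[Si](C)(C)Cl
Why: Standard silylation of the only hydroxyl group, which removes the one proton that would compete with the dithioacetal C–H in the next step.

**Step 16**
Reactants: 25 silylated benzofuranyl bis(phenylthio)acetal; 5 (5R)-5-(l-menthyloxy)furan-2(5H)-one; 9 4-(benzyloxy)-3-methoxybenzyl bromide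
Product: 28 (3R,4R,5R)-3-[4-(benzyloxy)-3-methoxybenzyl]-4-{[(2S,3R)-2-(4-benzyloxy-3-methoxyphenyl)-3-(tert-butyldimethylsilyloxymethyl)-7-methoxy-2,3-dihydro-1-benzofuran-5-yl]bis(phenylthio)methyl}-5-(l-menthyloxy)dihydrofuran-2(3H)-one, via lithiated dithioacetal 26 (not isolated), via lithium enolate 27 (not isolated)
Conditions: n-BuLi (1.05 equiv), THF, −78 °C, 1 h; 5 (1.1 equiv), THF, −78 °C, 2 h; 9 (1.5 equiv), DMPU (4 equiv), −78 → −20 °C; aq NH4Cl
Reagents that add atoms: none
Why: n-BuLi removes the only acidic proton of 25, and the soft, doubly sulfur-stabilised benzylic carbanion 26 attacks C4 of butenolide 5 in a Michael addition instead of the lactone carbonyl, giving lithium enolate 27, which bromide 9 then benzylates at C3 in an SN2 step accelerated by DMPU. The closest known reaction type is the tandem conjugate addition–enolate alkylation of lithiated aryl bis(phenylthio)methanes on 5-alkoxybutenolides, a standard entry to trans-dibenzylbutyrolactone lignans. No ring is closed, since 5 delivers the five-membered lactone intact and only the C4–C(SPh)2 and C3–CH2Ar bonds are made. C4 is set by the C5 menthyloxy group, which blocks one face of the flat butenolide so that the carbanion enters anti to it, and C3 is set by the new quaternary C(SPh)2Ar group, which sends the bromide to the opposite enolate face, so the 3,4-trans-4,5-trans lactone should form. The step needs 1,4- over 1,2-addition (secured by the soft carbanion), C-monoalkylation (secured by the reactive benzylic bromide and the hindered tertiary C3 of the product) and correct placement of the two nearly identical guaiacyl-type arms, which the order of addition fixes. C2 and C3 of the benzofuran are remote from the reacting carbon and carry no proton that n-BuLi removes at −78 °C in competition with the dithioacetal, so they pass through unchanged.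

**Step 17**
Reactants: 28 three-component adduct
Product: 29 (3R,4R,5R)-3-[4-(benzyloxy)-3-methoxybenzyl]-4-{[(2S,3R)-2-(4-benzyloxy-3-methoxyphenyl)-3-(tert-butyldimethylsilyloxymethyl)-7-methoxy-2,3-dihydro-1-benzofuran-5-yl]methyl}-5-(l-menthyloxy)dihydrofuran-2(3H)-one
Conditions: NiCl2·6H2O (10 equiv), NaBH4 (30 equiv, portionwise), MeOH–THF (3:1), 0 °C; filtration through Celite
Reagents that add atoms: none
Why: Nickel boride desulfurisation cleaves the two weak benzylic C–S bonds, whereas this milder relative of Raney Ni should leave the aryl benzyl ethers, the silyl ether and the ring C2–O bond intact, and no stereocentre is involved because the sulfur-bearing carbon becomes CH2.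

**Step 18**
Reactants: 29 desulfurised menthyloxy lactone
Product: 33 (3R,4R)-3-[4-(benzyloxy)-3-methoxybenzyl]-4-{[(2S,3R)-2-(4-benzyloxy-3-methoxyphenyl)-3-(hydroxymethyl)-7-methoxy-2,3-dihydro-1-benzofuran-5-yl]methyl}dihydrofuran-2(3H)-one (di-O-benzyl lappaol A), via formyl carboxylate 30 (not isolated), via hydroxy carboxylate 31 (not isolated), via silylated lactone 32 (not isolated)
Conditions: NaBH4 (4 equiv), KOH (3 equiv), EtOH–THF, rt; then 2 M aq HCl to pH 1, rt
Reagents that add atoms: none
Why: Hydroxide opens the acylal-type lactone to 30 with loss of menthol, borohydride traps the aldehyde as 31 before C4 can epimerise, and acidification closes the γ-lactone (32) and hydrolyses the primary silyl ether, the established conversion of a 5-alkoxybutyrolactone into the 5-unsubstituted lactone with C3 and C4 retained.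

**Step 19**
Reactants: 33 di-O-benzyl lappaol A
Product: 34 lappaol A
Conditions: H2 (1 atm), 10% Pd/C, EtOAc–EtOH (1:1), rt
Reagents that add atoms: none
Why: Catalytic hydrogenolysis removes the two primary aryl benzyl ethers, while the secondary, ring-bound benzylic C2–O bond reacts much more slowly under neutral conditions at 1 atm, so the reaction is stopped after two equivalents of hydrogen.

**Compound list**

1 | furfural | O=Cc1ccco1 | starting material
2 | 1-formyl-2,3,7-trioxabicyclo[2.2.1]hept-5-ene (furan endoperoxide) | O=CC12C=CC(OO1)O2 | intermediate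
3 | 5-hydroxyfuran-2(5H)-one (racemic) | O=C1C=CC(O)O1 | intermediate
4 | l-menthol, (1R,2S,5R)-2-isopropyl-5-methylcyclohexanol | CC(C)[C@@H]1CC[C@@H](C)C[C@H]1O | starting material
5 | (5R)-5-(l-menthyloxy)furan-2(5H)-one | O=C1C=C[C@H](O[C@@H]2C[C@H](C)CC[C@H]2C(C)C)O1 | intermediate
6 | vanillin | COc1cc(C=O)ccc1O | starting material
7 | 4-(benzyloxy)-3-methoxybenzaldehyde | COc1cc(C=O)ccc1OCc1ccccc1 | intermediate
8 | [4-(benzyloxy)-3-methoxyphenyl]methanol | COc1cc(CO)ccc1OCc1ccccc1 | intermediate
9 | 4-(benzyloxy)-3-methoxybenzyl bromide | COc1cc(CBr)ccc1OCc1ccccc1 | intermediate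
10 | 5-iodovanillin | Ic1cc(C=O)cc(OC)c1O | starting material
11 | 3-iodo-5-methoxy-4-(methoxymethoxy)benzaldehyde | Ic1cc(C=O)cc(OC)c1OCOC | intermediate
12 | 2-[3-iodo-5-methoxy-4-(methoxymethoxy)phenyl]-1,3-dioxolane | Ic1cc(C2OCCO2)cc(OC)c1OCOC | intermediate
13 | ethyl 2-[5-(1,3-dioxolan-2-yl)-3-methoxy-2-(methoxymethoxy)phenyl]acetate | CCOC(=O)Cc1cc(C2OCCO2)cc(OC)c1OCOC | intermediate
14 | 2-[5-(1,3-dioxolan-2-yl)-3-methoxy-2-(methoxymethoxy)phenyl]acetic acid | OC(=O)Cc1cc(C2OCCO2)cc(OC)c1OCOC | intermediate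
15 | (S)-4-benzyl-1,3-oxazolidin-2-one | O=C1N[C@@H](Cc2ccccc2)CO1 | starting material
16 | mixed anhydride of 14 with pivalic acid | CC(C)(C)C(=O)OC(=O)Cc1cc(C2OCCO2)cc(OC)c1OCOC | intermediate
17 | (S)-4-benzyl-3-(arylacetyl)oxazolidin-2-one | O=C1OC[C@H](Cc2ccccc2)N1C(=O)Cc1cc(C2OCCO2)cc(OC)c1OCOC | intermediate
18 | Z-dibutylboron enolate of 17 | CCCCB(CCCC)O/C(=C\c1cc(C2OCCO2)cc(OC)c1OCOC)N1[C@@H](Cc2ccccc2)COC1=O | intermediate
19 | dibutylboron aldolate of 20 | O=C1OC[C@H](Cc2ccccc2)N1C(=O)[C@H]([C@H](OB(CCCC)CCCC)c1ccc(OCc2ccccc2)c(OC)c1)c1cc(C2OCCO2)cc(OC)c1OCOC | intermediate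
20 | (4S,2'S,3'S) syn aldol imide | O=C1OC[C@H](Cc2ccccc2)N1C(=O)[C@H]([C@H](O)c1ccc(OCc2ccccc2)c(OC)c1)c1cc(C2OCCO2)cc(OC)c1OCOC | intermediate
21 | (1S,2R)-1,2-diarylpropane-1,3-diol (MOM ether, dioxolane) | OC[C@H]([C@H](O)c1ccc(OCc2ccccc2)c(OC)c1)c1cc(C2OCCO2)cc(OC)c1OCOC | intermediate
22 | 3-{(1S,2R)-1-[4-(benzyloxy)-3-methoxyphenyl]-1,3-dihydroxypropan-2-yl}-4-hydroxy-5-methoxybenzaldehyde | OC[C@H]([C@H](O)c1ccc(OCc2ccccc2)c(OC)c1)c1cc(C=O)cc(OC)c1O | intermediate
23 | (2S,3R)-2-[4-(benzyloxy)-3-methoxyphenyl]-3-(hydroxymethyl)-7-methoxy-2,3-dihydrobenzofuran-5-carbaldehyde | O=Cc1cc(OC)c2c(c1)[C@H](CO)[C@@H](c1ccc(OCc3ccccc3)c(OC)c1)O2 | intermediate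
24 | bis(phenylthio)acetal of 23 | c1ccc(cc1)SC(Sc1ccccc1)c1cc(OC)c2c(c1)[C@H](CO)[C@@H](c1ccc(OCc3ccccc3)c(OC)c1)O2 | intermediate
25 | TBS ether of 24 (key-step precursor) | c1ccc(cc1)SC(Sc1ccccc1)c1cc(OC)c2c(c1)[C@H](CO[Si](C)(C)C(C)(C)C)[C@@H](c1ccc(OCc3ccccc3)c(OC)c1)O2 | intermediate
26 | lithiated dithioacetal of 25 | [Li]C(Sc1ccccc1)(Sc1ccccc1)c1cc(OC)c2c(c1)[C@H](CO[Si](C)(C)C(C)(C)C)[C@@H](c1ccc(OCc3ccccc3)c(OC)c1)O2 | intermediate
27 | lithium enolate after conjugate addition | [Li]OC1=C[C@@H](C(Sc2ccccc2)(Sc2ccccc2)c2cc(OC)c3c(c2)[C@H](CO[Si](C)(C)C(C)(C)C)[C@@H](c2ccc(OCc4ccccc4)c(OC)c2)O3)[C@H](O[C@@H]2C[C@H](C)CC[C@H]2C(C)C)O1 | intermediate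
28 | (3R,4R,5R) three-component adduct | COc1cc(C[C@H]2C(=O)O[C@@H](O[C@@H]3C[C@H](C)CC[C@H]3C(C)C)[C@@H]2C(Sc2ccccc2)(Sc2ccccc2)c2cc(OC)c3c(c2)[C@H](CO[Si](C)(C)C(C)(C)C)[C@@H](c2ccc(OCc4ccccc4)c(OC)c2)O3)ccc1OCc1ccccc1 | intermediate
29 | (3R,4R,5R) desulfurised menthyloxy lactone | COc1cc(C[C@H]2C(=O)O[C@@H](O[C@@H]3C[C@H](C)CC[C@H]3C(C)C)[C@@H]2Cc2cc(OC)c3c(c2)[C@H](CO[Si](C)(C)C(C)(C)C)[C@@H](c2ccc(OCc4ccccc4)c(OC)c2)O3)ccc1OCc1ccccc1 | intermediate
30 | potassium (2R,3R)-2-(arylmethyl)-3-formyl-4-(benzofuranyl)butanoate | [K+].COc1cc(C[C@@H](C(=O)[O-])[C@H](C=O)Cc2cc(OC)c3c(c2)[C@H](CO[Si](C)(C)C(C)(C)C)[C@@H](c2ccc(OCc4ccccc4)c(OC)c2)O3)ccc1OCc1ccccc1 | intermediate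
31 | potassium (2R,3R)-2-(arylmethyl)-3-(hydroxymethyl)-4-(benzofuranyl)butanoate | [K+].COc1cc(C[C@@H](C(=O)[O-])[C@H](CO)Cc2cc(OC)c3c(c2)[C@H](CO[Si](C)(C)C(C)(C)C)[C@@H](c2ccc(OCc4ccccc4)c(OC)c2)O3)ccc1OCc1ccccc1 | intermediate
32 | (3R,4R) silylated dibenzyl lactone | COc1cc(C[C@H]2C(=O)OC[C@@H]2Cc2cc(OC)c3c(c2)[C@H](CO[Si](C)(C)C(C)(C)C)[C@@H](c2ccc(OCc4ccccc4)c(OC)c2)O3)ccc1OCc1ccccc1 | intermediate
33 | di-O-benzyl lappaol A | COc1cc(C[C@H]2C(=O)OC[C@@H]2Cc2cc(OC)c3c(c2)[C@H](CO)[C@@H](c2ccc(OCc4ccccc4)c(OC)c2)O3)ccc1OCc1ccccc1 | intermediate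
34 | lappaol A | COc1cc(C[C@H]2C(=O)OC[C@@H]2Cc2cc(OC)c3c(c2)[C@H](CO)[C@@H](c2ccc(O)c(OC)c2)O3)ccc1O | target

**Step count**

Total step count: 19.
Longest linear sequence: 14 steps (steps 6–19, from 5-iodovanillin).

**Steps most likely to fail**

**Step 16.** The crowded enolate 27 may be benzylated too slowly. Proton transfer, retro-Michael loss of the stabilised carbanion on warming, or erosion of facial control could then compete.

The fallback sets out from 25 and 5 and comes back to the route at 28. It makes the two bonds in separate operations.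
- The addition is quenched at −78 °C with aq NH4Cl, and the conjugate adduct F1 is isolated and freed from unreacted 25.
- Enolate 27 is regenerated cleanly with LiHMDS in THF–DMPU at −78 °C and treated with excess 9 at low temperature for as long as needed.
- The bulky C4 group still directs the bromide to the opposite face.

**Step 13.** Ionisation of the benzylic alcohol may run ahead of MOM cleavage. Several processes could then drain material:
- loss of the proton next to the cation;
- retro-Prins loss of formaldehyde from the free CH2OH arm;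
- intermolecular arylation;
- incomplete equilibration, which would lower the trans preference.

The fallback sets out from 21 and comes back at 25. It changes the order of events and separates deprotection from ring closure.
- The primary alcohol is silylated first (TBSCl, 1.05 equiv, imidazole, CH2Cl2, 0 °C) to give the primary silyl ether F2, which blocks the fragmentation.
- The aryl MOM ether and the dioxolane are removed under buffered, non-ionising conditions (TMSOTf, 2,2'-bipyridyl, MeCN, 0 °C, then H2O) to give the phenol aldehyde F3.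
- A short treatment with camphorsulfonic acid (5 mol%) in CH2Cl2 at 0 °C closes the ring to the silylated benzofuran aldehyde F4.
- PhSH with MgBr2·OEt2 in Et2O–CH2Cl2 at rt, mild enough for the silyl ether, gives 25.

**Step 17.** The nickel surface may act beyond the C–S bonds, by hydrogenolysis of aryl benzyl ethers or of the ring C2–O bond. It may also stall after the first sulfur at the crowded carbon. The basic borohydride medium may begin to open the acetal-lactone, although that premature opening only anticipates step 18.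

The fallback sets out from 28 and comes back at 29. It replaces the heterogeneous metal reduction by a homolytic chain reduction with Bu3SnH (5 equiv) and AIBN (portionwise) in toluene at 100 °C.
- Stannyl radicals attack sulfur only, so ethers, lactone and silyl ether are not touched.
- The reduction passes through the mono(phenylthio) lactone F5, an epimer mixture at the sulfur-bearing carbon.
- F5 can be isolated and resubmitted until 29 is reached.

**Further compounds**

F1 | step 16 | (4R,5R)-4-{[(2S,3R)-2-(4-benzyloxy-3-methoxyphenyl)-3-(tert-butyldimethylsilyloxymethyl)-7-methoxy-2,3-dihydrobenzofuran-5-yl]bis(phenylthio)methyl}-5-(l-menthyloxy)dihydrofuran-2(3H)-one | O=C1C[C@@H](C(Sc2ccccc2)(Sc2ccccc2)c2cc(OC)c3c(c2)[C@H](CO[Si](C)(C)C(C)(C)C)[C@@H](c2ccc(OCc4ccccc4)c(OC)c2)O3)[C@H](O[C@@H]2C[C@H](C)CC[C@H]2C(C)C)O1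
F2 | step 13 | (1S,2R)-1-[4-(benzyloxy)-3-methoxyphenyl]-3-(tert-butyldimethylsilyloxy)-2-[5-(1,3-dioxolan-2-yl)-3-methoxy-2-(methoxymethoxy)phenyl]propan-1-ol | CC(C)(C)[Si](C)(C)OC[C@H]([C@H](O)c1ccc(OCc2ccccc2)c(OC)c1)c1cc(C2OCCO2)cc(OC)c1OCOC
F3 | step 13 | 3-{(1S,2R)-1-[4-(benzyloxy)-3-methoxyphenyl]-3-(tert-butyldimethylsilyloxy)-1-hydroxypropan-2-yl}-4-hydroxy-5-methoxybenzaldehyde | CC(C)(C)[Si](C)(C)OC[C@H]([C@H](O)c1ccc(OCc2ccccc2)c(OC)c1)c1cc(C=O)cc(OC)c1O
F4 | step 13 | (2S,3R)-2-[4-(benzyloxy)-3-methoxyphenyl]-3-(tert-butyldimethylsilyloxymethyl)-7-methoxy-2,3-dihydrobenzofuran-5-carbaldehyde | O=Cc1cc(OC)c2c(c1)[C@H](CO[Si](C)(C)C(C)(C)C)[C@@H](c1ccc(OCc3ccccc3)c(OC)c1)O2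
F5 | step 17 | mono(phenylthio) analogue of 28 (epimer mixture at the sulfur-bearing carbon) | COc1cc(C[C@H]2C(=O)O[C@@H](O[C@@H]3C[C@H](C)CC[C@H]3C(C)C)[C@@H]2C(Sc2ccccc2)c2cc(OC)c3c(c2)[C@H](CO[Si](C)(C)C(C)(C)C)[C@@H](c2ccc(OCc4ccccc4)c(OC)c2)O3)ccc1OCc1ccccc1
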